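Start from 0.0399 min⁻¹, the rate constant of the step from L to E times [D]. D comes back from each step it enters, so [D] stays at its charge and L is lost by a pseudo-first-order law.

Z 0.050 M; D 9.5 mM; time 1.0 h

- the E standing at 1.0 h, as a percentage of the Z charged
- the change that raises the amount of E at 1.0 h, in percent of the Z charged most ("none" if none brings more than 2 percentage points) (larch / elm / alder / none)
- amount of E at 1.0 h, in percent of the Z charged, after larch

- larch: doubling the solubility in step 4, all else as stated
- elm: doubling the dissolution coefficient of step 4, all else as stated
- alder: doubling the amount of D, all else as stated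

    L ⇌ X (K1 = 0.047, k1 = 0.029 min⁻¹)
    L + D → D + E (k2 = 4.2 M⁻¹ min⁻¹)
    D + X → D + G (k3 = 8.4 M⁻¹ min⁻¹)
    Z ⇌ L, rate k4*(cs4 - [L]) while solid is left; crystals form when [L] > cs4 (cs4 = 29 mM, k4 = 0.15 min⁻¹)

How much goes the other way? L also turns reversibly into X, and D converts X to G. X relaxes with a half-life of 1.07 min, shorter than its 0.14 h towards G, so X follows L at [X]/[L] = 0.0416. The total loss constant of L is then 0.0432 min⁻¹, and 92.3% of the L lost becomes E.

Where does [L] stand while solid is left? Z feeds L at 0.15 min⁻¹ times the gap below the solubility 29 mM, and this supply equals the loss at 22.5 mM. Call this the standing level of L; it is approached in about 5.18 min.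

How long does the solid last? At the standing level L is lost at 0.972 mM min⁻¹, so by my reckoning Z is gone after 33.4 min. L then decays from its level to 7.14 mM at the asked time, which gives me 79.1%.

The same reckoning gives 83.6% for larch, where the level doubles. For elm it gives 81.8%. Alder, with the loss constant near 0.0858 min⁻¹, gives 91.5%, more than either of the others.

The forecast says 78.3%, alder and 83.1% after larch, on the grounds for alder that “rates double, about 1 mM is left”. My 79.1% stands 0.80 percentage points above its figure.

The flask gives 78.4%; alder is best at 13 points, against 4.8 points for larch and 2.7 points for elm, and larch reaches 83.2%.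

At 1.00 h this flask is still working off its pool, with L at 14.5% of the Z charged. The neighbour charged with 0.20 M of Z still has 61.7% of it as solid at 1.00 h, and for that flask I take L at the standing level 22.5 mM. E in that neighbour then grows at 0.898 mM min⁻¹ after the start-up 5.18 min, which makes 49.2 mM, or 24.6% of that charge, and that flask reads 24.5%.

Its constants belong to no real substance; the result is computed.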